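All runs come from a simulation from invented constants.

1. Time did little in run zeta, the flask in question: X read 28.9% at 8.00 min and 29.5% at 90.0 min. In the cooler run theta, X read 14.0% at 10.0 min and then flattened near 19.0%.

| setting | zeta | theta | flask |
|---|---|---|---|
| G | 0.037 M | 0.037 M | 0.037 M |
| Z | 2.5 equiv | 1.2 equiv | 2.50 equiv |
| temperature | 70 °C | 55 °C | 70 °C |
| remark | the very flask that is asked about, followed so far | run made earlier |  |
| time |  |  | 2.5 h |

| run | time / min | X / % |
|---|---|---|
| zeta | 8.00 | 28.9 |
| zeta | 15.0 | 28.8 |
| zeta | 40.0 | 29.1 |
| zeta | 90.0 | 29.5 |
| theta | 10.0 | 14.0 |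
| theta | 20.0 | 18.1 |
| theta | 50.0 | 19.0 |
| theta | 120 | 18.5 |

(readings scatter by 0.5 percentage points)

- amber: at 2.5 h add Z, 50.0% of the amount charged, then wait 50 min
- violet: at 2.5 h raise the temperature by 25 K, then wait 50 min
- red: change nothing and wait 50 min more
- teal: at 2.5 h add G, 50.0% of the amount charged, then wait 50 min

- the volume of additions can be left aside
- the numbers in the tables scatter by 0.5 percentage points (one standard deviation)
- a reading or a percentage of X counts all its forms, free or not

1. X, in percent of the G first charged, at 2.5 h
2. the remedy with the largest gain of X, or "none" below 2 percentage points (amber / violet / red / teal / none)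
3. X present, in percent of the G first charged, after red
4. X present, in percent of the G first charged, after teal

2. I began with the main step alone, G + Z → X. With 2.5 equiv of Z charged, that step gives X a ceiling of the whole G charge. Yet zeta's readings average 29.1%, and they do not fall, so X is not being lost.

3. Next I added one process, a first-order loss of Z on its own. A reversible step could also draw a flat line, and these readings do not separate the two, but I committed to the loss of Z. Each Z then becomes X with the share [G]/([G] + c). Summed over a run, [Z] charged = [G] turned + c·ln([G] before/[G] after). Zeta charged 0.0925 M of Z, and the readings give c = 0.238 M. I call c the split concentration, the [G] at which a Z is as likely to become X as to be lost.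

4. Then came the rest. Any other exit of Z is folded into c, since c was read from X. I have no reading of G, so for zeta I took [G] as the charge less X, 0.0262 M, an upper figure if G has other exits.

5. My reckoning followed. Zeta was flat long before the asked time, 2.5 h against 8.00 min, so I put X now and after red at 29.1%. X moved 0.6 percentage points from the first zeta reading to the last, against a scatter of 0.5 points. I read that as Z no longer feeding X, and on that reading I put teal at 29.1% and expected no gain from violet. The amber dose of 0.0462 M Z, put through the same sum with c, gains 11 points, more than the bar of 2 points. I chose amber.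

6. The forecast, which parts from me at teal, gave 29.2% now, teal as best, 29.2% after red and 41% after teal, on this ground: “That looks like an equilibrium”.

7. The flask gave 28.9% now and amber as best, with a gain of 11 points. Violet gained 0 points, red left 28.9%, and teal left 28.9%.

    J ⇌ X, rate k1*(cs1 - [X]) while solid is left; crystals form when [X] > cs1 (solubility = 33.0 mM, k = 9.61 min⁻¹)
    Z → Q (k = 0.470 min⁻¹, Ea = 87.0 kJ mol⁻¹)
    G + Z → E (k = 0.129 L mol⁻¹ min⁻¹, Ea = 77.0 kJ mol⁻¹)
    G + Z → X (k = 2.01 L mol⁻¹ min⁻¹, Ea = 68.0 kJ mol⁻¹)
    G + Z → D (k = 0.0327 L mol⁻¹ min⁻¹, Ea = 60.0 kJ mol⁻¹)
    (constants at 70 °C)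

Flask zeta had come to rest. At 150 min Z, the limiting reagent despite its excess charge, stood at 0% of its charge, with 68.8% of the G still free. Left until 1500 min, the flask reads X 28.9%, so the extra time changes nothing.

For a neighbour flask, with 0.015 M of G at the same equivalents, the same c gives 13.8% X. The computed flask gives 13.9%.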